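**Retrosynthetic overview**

1. Feature: without the two CH2OAc carbons (C9 on C8, C9' on C8') the skeleton is an (E)-1,4-diarylbut-2-ene, C7–C8=C8'–C7'. The like (8R,8'R) configuration is what suprafacial delivery of a C9–C9' two-carbon unit across the (E)-C8=C8' bond gives.
2. Justin C 17 ⇐ O-benzyl diacetate 16 ⇐ diol 15 ⇐ trans-γ-lactone 14 ⇐ ozonolysis of the C9=C9' bond of silyl enol ether 11 ⇐ cyclobutanone 10.
3. Key disconnection: 10 ⇐ alkene 4 + keteniminium ion 8 (the C9–C9' unit, from amide 6) by [2+2] cycloaddition. It forms C8–C9 and C8'–C9' and closes the cyclobutane C8–C8'–C9'–C9. Either orientation of the carbonyl group leads to the same diol 15.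
4. Alkene 4 ⇐ cross-metathesis of benzyl ether 2 (from 4-allyl-2,6-dimethoxyphenol 1) with methyl eugenol 3.
5. Ring order: the cyclobutane (step 4) is the only carbocycle built and is cleaved in step 6. The lactone ring of 14 is a passing device, opened in step 7.

Key step: step 4

Assumption (sense of induction): the (2S,5S)-auxiliary is taken to direct the two-carbon unit to the alkene face that leads to the (8R,8'R) series. This is not secured for an acyclic (E)-alkene and is to be checked on the first batch of 15; if the sense is opposite, the commercial (2R,5R)-amine is carried through the identical steps.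

Remark (regioisomeric companions): step 4 gives 9 and 10 together with the regioisomers in which the C=N+ or C=O carbon is bonded to C8 instead of C8'. These companions have the same configuration at C8 and C8', are carried unseparated beside 10, 11, 12, 13 and 14 through steps 5 and 6 under the name "the companion of N", and become the single diol 15 in step 7. Their structures are: companion of 9 COc1ccc(C[C@@H](C4=[N+]5[C@@H](C)CC[C@@H]5C)[C@H](C4)Cc2cc(OC)c(OCc3ccccc3)c(OC)c2)cc1OC.[O-]S(=O)(=O)C(F)(F)F; of 10 COc1ccc(C[C@@H](C4=O)[C@H](C4)Cc2cc(OC)c(OCc3ccccc3)c(OC)c2)cc1OC; of 11 COc1ccc(C[C@@H](C(O[Si](C)(C)C)=C4)[C@H]4Cc2cc(OC)c(OCc3ccccc3)c(OC)c2)cc1OC; of 12 COc1ccc(C[C@@H](C(=O)O[Si](C)(C)C)[C@H](C(OC)OO)Cc2cc(OC)c(OCc3ccccc3)c(OC)c2)cc1OC; of 13 COc1ccc(C[C@@H](C(=O)O)[C@H](CO)Cc2cc(OC)c(OCc3ccccc3)c(OC)c2)cc1OC; of 14 COc1ccc(C[C@@H](C(=O)O5)[C@H](C5)Cc2cc(OC)c(OCc3ccccc3)c(OC)c2)cc1OC.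

Step 1
Reactants: 1 4-allyl-2,6-dimethoxyphenol
Product: 2 5-allyl-2-(benzyloxy)-1,3-dimethoxybenzene
Conditions: BnBr, K2CO3, DMF, 50 °C
Reagents that add atoms: benzyl bromide, BrCc1ccccc1
Why: Williamson ether synthesis (SN2 of the phenoxide on benzyl bromide); the benzyl ether masks the only acidic OH through the base, oxidant and hydride steps and is removable at the end by hydrogenolysis without touching the acetates.

Step 2
Reactants: 2 5-allyl-2-(benzyloxy)-1,3-dimethoxybenzene, 3 methyl eugenol (4-allyl-1,2-dimethoxybenzene)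
Product: 4 (E)-2-(benzyloxy)-5-[4-(3,4-dimethoxyphenyl)but-2-en-1-yl]-1,3-dimethoxybenzene
Conditions: 3 (3 equiv), second-generation Grubbs catalyst RuCl2(H2IMes)(PCy3)(=CHPh) (3 mol %), 1,4-benzoquinone (10 mol %), CH2Cl2, 40 °C, argon purge; chromatography on SiO2, then on AgNO3-impregnated SiO2
Reagents that add atoms: none
Why: Olefin cross-metathesis of two allylarenes of equal reactivity, driven by loss of ethylene and by the excess of 3; secondary metathesis should favour the (E)-isomer, benzoquinone suppresses Ru–H migration of the double bond into conjugation, and the homodimers (different number of benzyloxy groups) and the (Z)-isomer (stronger Ag+ complexation) are removed by chromatography.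

Step 3
Reactants: 5 (2S,5S)-2,5-dimethylpyrrolidine
Product: 6 1-[(2S,5S)-2,5-dimethylpyrrolidin-1-yl]ethan-1-one
Conditions: Ac2O, Et3N, DMAP (cat.), CH2Cl2, 0 °C → rt
Reagents that add atoms: acetic anhydride, CC(=O)OC(C)=O
Why: DMAP-catalysed N-acylation of the secondary amine; the two stereocentres are not involved.

Step 4
Reactants: 6 1-[(2S,5S)-2,5-dimethylpyrrolidin-1-yl]ethan-1-one, 4 (E)-2-(benzyloxy)-5-[4-(3,4-dimethoxyphenyl)but-2-en-1-yl]-1,3-dimethoxybenzene
Product: 10 (2R,3S)-2-[4-(benzyloxy)-3,5-dimethoxybenzyl]-3-(3,4-dimethoxybenzyl)cyclobutan-1-one, via O-triflyl iminium triflate 7 (not isolated), via keteniminium triflate 8 (not isolated), via cyclobutaniminium triflate 9 (not isolated)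
Conditions: 6 (1.5 equiv), Tf2O (1.5 equiv), ClCH2CH2Cl, −20 °C; then 4 (1.0 equiv), 2,4,6-collidine (1.8 equiv), −20 → 60 °C; then H2O, 60 °C (two-phase); aq. NaHCO3 work-up
Reagents that add atoms: water, O; trifluoromethanesulfonic anhydride, O=S(=O)(OS(=O)(=O)C(F)(F)F)C(F)(F)F (its atoms stay in 7, 8 and 9 only, not in 10)
Why: Tf2O O-sulfonylates amide 6 to the iminium triflate 7, collidine removes an acetyl proton and triflate leaves to give the linear keteniminium ion 8, and the C8=C8' π bond of 4 attacks its central carbon in an orthogonal, asynchronous [2+2] cycloaddition (bond to the iminium carbon first, bond from the CH2 terminus closing before rotation about C8–C8' can occur); the closest known reaction type is the cycloaddition of keteniminium triflates of tertiary amides, 2,5-dimethylpyrrolidine amides included, to unactivated alkenes, which gives cyclobutanones after hydrolysis. The one ring formed, the cyclobutane C8–C8'–C9'–C9, is closed by the cycloaddition itself, the two new σ bonds C8–C9 and C8'–C9' being made on the same face of the alkene. Since the addition is suprafacial on the alkene, the (E) geometry of 4 becomes the trans relation of the two arylmethyl groups, so the relative configuration of C8 and C8' rests on the geometric purity of 4. The absolute configuration rests on the auxiliary: its C2 axis makes the two faces of the C=N+ bond of 8 equivalent and puts one methyl group beside the attacked carbon on each, so the alkene should approach with a vinylic hydrogen, not an arylmethyl group, next to that methyl group, which tells its enantiotopic faces apart. Regioselectivity is not needed, since the alkene termini differ only in remote ring substituents and 9, 10 and their companions carry the same configuration at C8 and C8'; what is needed is face selectivity (auxiliary) and chemoselectivity for the alkene over the alkoxyarene rings, served by activating the amide before 4 is added and by keeping the excess of 8 small. Water then hydrolyses the C=N+ bond of 9 to the ketone 10 and releases amine 5, and any enamine–iminium equilibration at the α-carbon can only return the more stable trans isomer, because the β-stereocentre is fixed.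

Step 5
Reactants: 10 (2R,3S)-2-[4-(benzyloxy)-3,5-dimethoxybenzyl]-3-(3,4-dimethoxybenzyl)cyclobutan-1-one
Product: 11 {[(3S,4R)-4-[4-(benzyloxy)-3,5-dimethoxybenzyl]-3-(3,4-dimethoxybenzyl)cyclobut-1-en-1-yl]oxy}trimethylsilane
Conditions: LiN(iPr)2 (LDA, commercial solution), Me3SiCl (present from the start), THF, −78 °C; non-aqueous work-up (pentane, filtration), used crude
Reagents that add atoms: chlorotrimethylsilane, C[Si](C)(C)Cl
Why: Kinetic enolisation by the hindered amide base at the unsubstituted ring CH2 (C9 in 10, C9' in its companion) with in situ O-silylation (internal quench) should give the less substituted silyl enol ether before enolate equilibration or aldol self-condensation of the strained ketone can occur; C8 and C8' are untouched and the companion reacts in the same way.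

Step 6
Reactants: 11 {[(3S,4R)-4-[4-(benzyloxy)-3,5-dimethoxybenzyl]-3-(3,4-dimethoxybenzyl)cyclobut-1-en-1-yl]oxy}trimethylsilane
Product: 14 (3R,4R)-3-[4-(benzyloxy)-3,5-dimethoxybenzyl]-4-(3,4-dimethoxybenzyl)dihydrofuran-2(3H)-one, via methoxy hydroperoxide 12 (not isolated), via hydroxy acid 13 (not isolated)
Conditions: O3, CH2Cl2–MeOH, Sudan Red 7B (indicator), −78 °C; NaBH4, −78 °C → rt; 1 M HCl, then TsOH (cat.), CH2Cl2, rt
Reagents that add atoms: ozone, [O-][O+]=O; methanol, CO (its atoms stay in 12 only, not in 14)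
Why: Ozonolysis of the silyl enol ether (Criegee cleavage in methanol to the silyl ester and methoxy hydroperoxide 12) breaks the C9–C9' bond, the electron-rich enol ether C=C being expected to react far faster than the alkoxyarene rings (end point shown by the dye); cold borohydride reduces the peroxidic carbon to the primary alcohol before the neighbouring stereocentre can epimerise and leaves the carboxylate untouched, and acid closes hydroxy acid 13 to the trans γ-lactone, the companion giving the lactone with the carbonyl group on the C8 side.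

Step 7
Reactants: 14 (3R,4R)-3-[4-(benzyloxy)-3,5-dimethoxybenzyl]-4-(3,4-dimethoxybenzyl)dihydrofuran-2(3H)-one
Product: 15 (2R,3R)-2-[4-(benzyloxy)-3,5-dimethoxybenzyl]-3-(3,4-dimethoxybenzyl)butane-1,4-diol
Conditions: LiAlH4, THF, 0 °C → rt; H2O, aq. NaOH work-up
Reagents that add atoms: none
Why: LiAlH4 reduction of a γ-lactone to the 1,4-diol; 14 and its companion give the same diol, so the regioisomeric mixture becomes one compound here, and no stereocentre is touched.

Step 8
Reactants: 15 (2R,3R)-2-[4-(benzyloxy)-3,5-dimethoxybenzyl]-3-(3,4-dimethoxybenzyl)butane-1,4-diol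
Product: 16 (2R,3R)-2-[4-(benzyloxy)-3,5-dimethoxybenzyl]-3-(3,4-dimethoxybenzyl)butane-1,4-diyl diacetate
Conditions: Ac2O, pyridine, DMAP (cat.), CH2Cl2, rt
Reagents that add atoms: acetic anhydride, CC(=O)OC(C)=O
Why: DMAP-catalysed O-acetylation of the two primary alcohols.

Step 9
Reactants: 16 (2R,3R)-2-[4-(benzyloxy)-3,5-dimethoxybenzyl]-3-(3,4-dimethoxybenzyl)butane-1,4-diyl diacetate
Product: 17 Justin C [(2R,3R)-2-(3,4-dimethoxybenzyl)-3-(4-hydroxy-3,5-dimethoxybenzyl)butane-1,4-diyl diacetate]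
Conditions: H2 (1 atm), Pd/C (10 wt % Pd), EtOAc, rt
Reagents that add atoms: none
Why: Catalytic hydrogenolysis of the aryl benzyl ether; alkyl acetates, aryl methyl ethers and the stereocentres are inert under these neutral conditions.

**Compound list**

1 | 4-allyl-2,6-dimethoxyphenol | COc1cc(CC=C)cc(OC)c1O | starting material
2 | 5-allyl-2-(benzyloxy)-1,3-dimethoxybenzene | COc1cc(CC=C)cc(OC)c1OCc1ccccc1 | intermediate
3 | methyl eugenol (4-allyl-1,2-dimethoxybenzene) | COc1ccc(CC=C)cc1OC | starting material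
4 | (E)-2-(benzyloxy)-5-[4-(3,4-dimethoxyphenyl)but-2-en-1-yl]-1,3-dimethoxybenzene | COc1ccc(C/C=C/Cc2cc(OC)c(OCc3ccccc3)c(OC)c2)cc1OC | intermediate
5 | (2S,5S)-2,5-dimethylpyrrolidine | C[C@H]1CC[C@H](C)N1 | starting material
6 | 1-[(2S,5S)-2,5-dimethylpyrrolidin-1-yl]ethan-1-one | CC(=O)N1[C@@H](C)CC[C@@H]1C | intermediate
7 | (2S,5S)-2,5-dimethyl-1-{1-[(trifluoromethanesulfonyl)oxy]ethylidene}pyrrolidin-1-ium trifluoromethanesulfonate | CC(OS(=O)(=O)C(F)(F)F)=[N+]1[C@@H](C)CC[C@@H]1C.[O-]S(=O)(=O)C(F)(F)F | intermediate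
8 | (2S,5S)-1-ethenylidene-2,5-dimethylpyrrolidin-1-ium trifluoromethanesulfonate | C=C=[N+]1[C@@H](C)CC[C@@H]1C.[O-]S(=O)(=O)C(F)(F)F | intermediate
9 | (2S,5S)-1-[(2R,3S)-2-[4-(benzyloxy)-3,5-dimethoxybenzyl]-3-(3,4-dimethoxybenzyl)cyclobutylidene]-2,5-dimethylpyrrolidin-1-ium trifluoromethanesulfonate | COc1ccc(C[C@@H](CC4=[N+]5[C@@H](C)CC[C@@H]5C)[C@H]4Cc2cc(OC)c(OCc3ccccc3)c(OC)c2)cc1OC.[O-]S(=O)(=O)C(F)(F)F | intermediate
10 | (2R,3S)-2-[4-(benzyloxy)-3,5-dimethoxybenzyl]-3-(3,4-dimethoxybenzyl)cyclobutan-1-one | COc1ccc(C[C@@H](CC4=O)[C@H]4Cc2cc(OC)c(OCc3ccccc3)c(OC)c2)cc1OC | intermediate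
11 | {[(3S,4R)-4-[4-(benzyloxy)-3,5-dimethoxybenzyl]-3-(3,4-dimethoxybenzyl)cyclobut-1-en-1-yl]oxy}trimethylsilane | COc1ccc(C[C@@H](C=C4O[Si](C)(C)C)[C@H]4Cc2cc(OC)c(OCc3ccccc3)c(OC)c2)cc1OC | intermediate
12 | trimethylsilyl (2R,3R)-2-[4-(benzyloxy)-3,5-dimethoxybenzyl]-3-(3,4-dimethoxybenzyl)-4-hydroperoxy-4-methoxybutanoate (both C4 epimers) | COc1ccc(C[C@@H](C(OC)OO)[C@H](C(=O)O[Si](C)(C)C)Cc2cc(OC)c(OCc3ccccc3)c(OC)c2)cc1OC | intermediate
13 | (2R,3R)-2-[4-(benzyloxy)-3,5-dimethoxybenzyl]-3-(3,4-dimethoxybenzyl)-4-hydroxybutanoic acid | COc1ccc(C[C@@H](CO)[C@H](C(=O)O)Cc2cc(OC)c(OCc3ccccc3)c(OC)c2)cc1OC | intermediate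
14 | (3R,4R)-3-[4-(benzyloxy)-3,5-dimethoxybenzyl]-4-(3,4-dimethoxybenzyl)dihydrofuran-2(3H)-one | COc1ccc(C[C@@H](CO5)[C@H](C5=O)Cc2cc(OC)c(OCc3ccccc3)c(OC)c2)cc1OC | intermediate
15 | (2R,3R)-2-[4-(benzyloxy)-3,5-dimethoxybenzyl]-3-(3,4-dimethoxybenzyl)butane-1,4-diol | COc1ccc(C[C@@H](CO)[C@H](CO)Cc2cc(OC)c(OCc3ccccc3)c(OC)c2)cc1OC | intermediate
16 | (2R,3R)-2-[4-(benzyloxy)-3,5-dimethoxybenzyl]-3-(3,4-dimethoxybenzyl)butane-1,4-diyl diacetate | COc1ccc(C[C@@H](COC(C)=O)[C@H](COC(C)=O)Cc2cc(OC)c(OCc3ccccc3)c(OC)c2)cc1OC | intermediate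
17 | Justin C [(2R,3R)-2-(3,4-dimethoxybenzyl)-3-(4-hydroxy-3,5-dimethoxybenzyl)butane-1,4-diyl diacetate] | COc1ccc(C[C@@H](COC(C)=O)[C@H](COC(C)=O)Cc2cc(OC)c(O)c(OC)c2)cc1OC | target

**Step count**

Total: 9 steps. Longest linear sequence: 8 steps (steps 1, 2, 4, 5, 6, 7, 8, 9 from 1); step 3 is a one-step side branch.

**Steps most likely to fail**

Step 4. Two processes may spoil it: insufficient discrimination between the enantiotopic faces of an acyclic (E)-alkene by the auxiliary, and Friedel–Crafts-type attack of the iminium or keteniminium ion on the alkoxyarene rings instead of the alkene. The fallback sets the two stereocentres by auxiliary-controlled enolate alkylations; it sets out from 2 and comes back to the route at diol 15. Hydroboration–oxidation of 2 (9-BBN, THF; NaOH, H2O2) would give 3-[4-(benzyloxy)-3,5-dimethoxyphenyl]propan-1-ol F1. Oxidation (TEMPO, PhI(OAc)2, MeCN–H2O) would give 3-[4-(benzyloxy)-3,5-dimethoxyphenyl]propanoic acid F2. Mixed-anhydride acylation (t-BuCOCl, Et3N; then (S)-4-benzyloxazolidin-2-one lithiated with n-C4H9Li, THF, −78 °C) would give (S)-4-benzyl-3-{3-[4-(benzyloxy)-3,5-dimethoxyphenyl]propanoyl}oxazolidin-2-one F3. Evans alkylation of its (Z)-enolate (NaN(SiMe3)2, BrCH2CO2t-Bu, THF, −78 °C), on the face opposite the auxiliary benzyl group, would give tert-butyl (R)-3-[4-(benzyloxy)-3,5-dimethoxybenzyl]-4-[(S)-4-benzyl-2-oxooxazolidin-3-yl]-4-oxobutanoate F4. Reductive removal of the auxiliary (LiBH4, THF, 0 °C) would give tert-butyl (R)-3-[4-(benzyloxy)-3,5-dimethoxybenzyl]-4-hydroxybutanoate F5, and acid (TsOH, toluene, 60 °C) would close (R)-4-[4-(benzyloxy)-3,5-dimethoxybenzyl]dihydrofuran-2(3H)-one F6. Alkylation of its lithium enolate (LiN(SiMe3)2, 3,4-dimethoxybenzyl bromide, THF, −78 °C), anti to the C4 substituent, would give (3R,4R)-4-[4-(benzyloxy)-3,5-dimethoxybenzyl]-3-(3,4-dimethoxybenzyl)dihydrofuran-2(3H)-one F7, the companion of 14. LiAlH4 (THF, 0 °C → rt) would reduce it to diol 15, which continues through steps 8 and 9.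

Step 6. Over-oxidation of the electron-rich rings or of the benzyl ether by ozone, hydrolysis of the silyl enol ether back to the ketone before cleavage, or epimerisation next to the peroxidic carbon before reduction may occur. The fallback cleaves the same bond through an α-ketol; it sets out from 11 (and its companion) and comes back at hydroxy acid 13 (and its companion). Rubottom oxidation with dimethyldioxirane (acetone–CH2Cl2, −40 °C; then citric acid, MeOH) would give (2R,3R)-2-[4-(benzyloxy)-3,5-dimethoxybenzyl]-3-(3,4-dimethoxybenzyl)-4-hydroxycyclobutan-1-one F8 and, from the companion, (2R,3R)-3-[4-(benzyloxy)-3,5-dimethoxybenzyl]-2-(3,4-dimethoxybenzyl)-4-hydroxycyclobutan-1-one F9, each as both C4 epimers. NaIO4 (THF–pH 7 buffer, 0 °C) would cleave the ketol C–C bond to (2R,3R)-2-[4-(benzyloxy)-3,5-dimethoxybenzyl]-3-(3,4-dimethoxybenzyl)-4-oxobutanoic acid F10 and (2R,3R)-3-[4-(benzyloxy)-3,5-dimethoxybenzyl]-2-(3,4-dimethoxybenzyl)-4-oxobutanoic acid F11. NaBH4 added to the same pot would reduce the aldehydes to 13 and its companion, which lactonise as in step 6.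

Step 2. Incomplete removal of the (Z)-isomer, which would be carried on as the cis-cyclobutanone and erode the stereochemical purity, and migration of the double bond into conjugation are the dangers. The fallback fixes the geometry before the second aryl group is attached; it sets out from 2 and comes back at 4. Cross-metathesis of 2 with vinylboronic acid pinacol ester (second-generation Grubbs catalyst RuCl2(H2IMes)(PCy3)(=CHPh), CH2Cl2, 40 °C) would give (E)-2-{3-[4-(benzyloxy)-3,5-dimethoxyphenyl]prop-1-en-1-yl}-4,4,5,5-tetramethyl-1,3,2-dioxaborolane F12, in which the bulky boryl group favours the (E)-isomer and which can be purified. Suzuki–Miyaura coupling with 3,4-dimethoxybenzyl bromide (Pd(PPh3)4, K2CO3, THF–H2O, 60 °C) proceeds with retention of the alkene geometry and would give 4.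

**Further compounds**

F1 | step 4 | 3-[4-(benzyloxy)-3,5-dimethoxyphenyl]propan-1-ol | COc1cc(CCCO)cc(OC)c1OCc1ccccc1
F2 | step 4 | 3-[4-(benzyloxy)-3,5-dimethoxyphenyl]propanoic acid | COc1cc(CCC(=O)O)cc(OC)c1OCc1ccccc1
F3 | step 4 | (S)-4-benzyl-3-{3-[4-(benzyloxy)-3,5-dimethoxyphenyl]propanoyl}oxazolidin-2-one | COc1cc(CCC(=O)N2[C@@H](Cc3ccccc3)COC2=O)cc(OC)c1OCc1ccccc1
F4 | step 4 | tert-butyl (R)-3-[4-(benzyloxy)-3,5-dimethoxybenzyl]-4-[(S)-4-benzyl-2-oxooxazolidin-3-yl]-4-oxobutanoate | COc1cc(C[C@H](CC(=O)OC(C)(C)C)C(=O)N2[C@@H](Cc3ccccc3)COC2=O)cc(OC)c1OCc1ccccc1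
F5 | step 4 | tert-butyl (R)-3-[4-(benzyloxy)-3,5-dimethoxybenzyl]-4-hydroxybutanoate | COc1cc(C[C@H](CC(=O)OC(C)(C)C)CO)cc(OC)c1OCc1ccccc1
F6 | step 4 | (R)-4-[4-(benzyloxy)-3,5-dimethoxybenzyl]dihydrofuran-2(3H)-one | O=C1C[C@H](CO1)Cc1cc(OC)c(OCc2ccccc2)c(OC)c1
F7 | step 4 | (3R,4R)-4-[4-(benzyloxy)-3,5-dimethoxybenzyl]-3-(3,4-dimethoxybenzyl)dihydrofuran-2(3H)-one | COc1ccc(C[C@@H](C(=O)O5)[C@H](C5)Cc2cc(OC)c(OCc3ccccc3)c(OC)c2)cc1OC
F8 | step 6 | (2R,3R)-2-[4-(benzyloxy)-3,5-dimethoxybenzyl]-3-(3,4-dimethoxybenzyl)-4-hydroxycyclobutan-1-one (C4 epimers) | COc1ccc(C[C@@H](C(O)C4=O)[C@H]4Cc2cc(OC)c(OCc3ccccc3)c(OC)c2)cc1OC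
F9 | step 6 | (2R,3R)-3-[4-(benzyloxy)-3,5-dimethoxybenzyl]-2-(3,4-dimethoxybenzyl)-4-hydroxycyclobutan-1-one (C4 epimers) | COc1ccc(C[C@@H](C4=O)[C@H](C4O)Cc2cc(OC)c(OCc3ccccc3)c(OC)c2)cc1OC
F10 | step 6 | (2R,3R)-2-[4-(benzyloxy)-3,5-dimethoxybenzyl]-3-(3,4-dimethoxybenzyl)-4-oxobutanoic acid | COc1ccc(C[C@@H](C=O)[C@H](C(=O)O)Cc2cc(OC)c(OCc3ccccc3)c(OC)c2)cc1OC
F11 | step 6 | (2R,3R)-3-[4-(benzyloxy)-3,5-dimethoxybenzyl]-2-(3,4-dimethoxybenzyl)-4-oxobutanoic acid | COc1ccc(C[C@@H](C(=O)O)[C@H](C=O)Cc2cc(OC)c(OCc3ccccc3)c(OC)c2)cc1OC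
F12 | step 2 | (E)-2-{3-[4-(benzyloxy)-3,5-dimethoxyphenyl]prop-1-en-1-yl}-4,4,5,5-tetramethyl-1,3,2-dioxaborolane | COc1cc(C/C=C/B2OC(C)(C)C(C)(C)O2)cc(OC)c1OCc1ccccc1
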